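If the impurity takes initiator one for one, it is the limiting reagent of that step, with less of it charged than of initiator, and the leftover initiator is what can begin chains. The charge of 0.60 mM less 0.22 mM leaves 0.380 mM. This leftover is the chain budget n, the initiator charge minus the impurity charge. It is a guess, and it is the same in green and blue.

all flasks: initiator 0.60 mM; impurity 0.22 mM
- midnight: free monomer 0.40 M; run made earlier
- summer: free monomer 1.4 M; run made earlier
- green: free monomer 0.30 M; time 10 d
- blue: free monomer 1.0 M; time 10 d

| run | time / d | monomer in chains / % | free monomer / % |
|---|---|---|---|
| midnight | 0.833 | 20 | 64 |
| midnight | 2.50 | 40 | 21 |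
| midnight | 5.00 | 45 | 7 |
| midnight | 8.00 | 43 | 3 |
| summer | 0.833 | 30 | 57 |
| summer | 2.50 | 52 | 17 |
| summer | 5.00 | 54 | 6 |
| summer | 8.00 | 62 | 0 |

(standard deviation of a reading: 2 percentage points)

- which of the two ends with the longer chains by the average number of monomer units in a chain (chains begun, living or dead) ("neither" if they lie within 10 %) (green / blue / neither)
- average number of monomer units in a chain (chains begun, living or dead) at the end, green
- average number of monomer units in a chain (chains begun, living or dead) at the end, blue

- the average divides the monomer in chains by the number of chains begun, living and dead together
- the earlier runs do not show the number of chains; that part of a forecast is a guess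

The average length is then the monomer in chains at the end over n. The curve of monomer in chains is drawn from the midnight run, the nearest to green. Free monomer there gives a first-order constant λ and a half-life:

λ = 0.624 /d, half-life = 1.11 d

In the midnight run, monomer in chains starts with a slope of 0.240 /d of the charge, as read from the first point. Its last two readings give a level:

midnight level = 44.0 %; knee = level/slope = 1.83 d

The summer run, taken for blue, gives a level of 58.0 %. The asked 10 d is 9.01 half-lives, so this reckoning puts both ends on their levels, unadjusted for charge:

green: level × 0.30 M / n = 347

blue: level × 1.0 M / n = 1530

The forecast names blue, with 330 for green (195 to 410) and 1430 for blue (850 to 1750). Both numbers are less than this reckoning gives. On the count it says: “If the impurity destroys initiator one-for-one, about 0.38 mM of chains begin”.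

Green ends at 294 and blue at 1550, so blue holds the longer chains, as forecast, and both lie inside the forecast's ranges.

    free monomer + initiator → living end + monomer in chains (k = 0.00550 /M/min)
    free monomer + living end → monomer in chains + living end, rate k2*[living end]*[free monomer] (k = 1.00 /M/min)
    monomer in chains + living end → free monomer + living end, rate k3*[living end] as long as [monomer in chains] is above zero (k = 0.0300 /min)
    initiator + impurity → spent initiator A (k = 320 /M/min)
    free monomer + initiator → spent initiator B (k = 5.90 × 10⁻⁴ /M/min)
    free monomer → uncatalysed product (k = 2.10 × 10⁻⁴ /min)

Living end stands at 3.41 × 10⁻⁴ M in green and 3.43 × 10⁻⁴ M in blue, less than n. With the monomer in chains at 10 d, n gives 264 for green and 1400 for blue. The same flask as green charged with 0.0024 M of initiator has a budget of 2.18 mM. Its 48.0 % of monomer in chains then gives 66.1, against 75.0 from the simulation.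

The earlier runs and the new flask were computed for an exercise; the scatter is artificial.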